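**Retrosynthetic overview**
- The target (all-cis 2R,3R,6S piperidine) is disconnected at the cinnamoyl Cβ–aryl bond: a Heck coupling of an N-Boc, ketal-protected cassine 3-O-acrylate with MOM-protected 4-bromoguaiacol (from catechol), then one acidic global deprotection.
- The three ring stereocentres are set together by a proposed catalytic asymmetric hydrogenation of a 2,3,6-trisubstituted pyridine.
- The ring C6–side-chain bond comes from a B-alkyl Suzuki–Miyaura coupling of 3-benzyloxy-6-iodo-2-methylpyridine (from 2-methylpyridin-3-ol) with a C12 alkene ketal.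
- The C12 alkene ketal comes from a Cu-catalysed sp3–sp3 coupling of the Grignard of 6-chlorohexan-2-one ethylene ketal with 6-bromohex-1-ene.
- Ring order: no ring is built de novo. The piperidine is the dearomatised pyridine nucleus and the arene comes from catechol.

Assumption: simple reagents and protecting-group sources (ethylene glycol, BnBr, Boc2O, MOMCl, MeI, I2, NBS, 9-BBN) are treated as reagents and are not numbered.
Assumption: the sense of induction of the new hydrogenation cannot be predicted; the (S)-ligand is written, and the (R)-ligand is used instead if the first run gives ent-9.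

**Route**

Step 1
Reactants: 1, 6-chlorohexan-2-one
Product: 2, 2-(4-chlorobutyl)-2-methyl-1,3-dioxolane
Conditions: HOCH2CH2OH (1.5 equiv), p-TsOH·H2O (2 mol%), toluene, Dean–Stark, reflux
Reagents that add atoms: ethylene glycol, OCCO
Why: Acid-catalysed ketalisation with azeotropic water removal masks the methyl ketone for the Grignard, Suzuki and hydrogenation steps; no stereocentre is involved.

Step 2
Reactants: 2, 2-(4-chlorobutyl)-2-methyl-1,3-dioxolane; 3, 6-bromohex-1-ene
Product: 4, 2-(dec-9-en-1-yl)-2-methyl-1,3-dioxolane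
Conditions: (i) 2 (1.25 equiv), Mg, cat. I2/BrCH2CH2Br, THF, reflux; (ii) 3, Li2CuCl4 (3 mol%), THF/NMP, 0 °C → rt
Reagents that add atoms: none
Why: Kochi-type Cu-catalysed sp3–sp3 coupling of a primary Grignard with a primary bromide; the Grignard is made on the ketal chloride, not the hexenyl bromide, to avoid 5-exo radical cyclisation, and the ketal and terminal alkene are inert.

Step 3
Reactants: 5, 2-methylpyridin-3-ol
Product: 6, 6-iodo-2-methylpyridin-3-ol
Conditions: I2 (1.05 equiv), Na2CO3, H2O, rt
Reagents that add atoms: iodine, II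
Why: Electrophilic aromatic iodination of the pyridinolate; with C2 blocked by methyl, substitution goes to C6 (para to O–, α to N).

Step 4
Reactants: 6, 6-iodo-2-methylpyridin-3-ol
Product: 7, 3-(benzyloxy)-6-iodo-2-methylpyridine
Conditions: BnBr, K2CO3, DMF, rt
Reagents that add atoms: benzyl bromide, BrCc1ccccc1
Why: Williamson O-alkylation; the ring nitrogen is flanked by Me and I (hindered, electron-poor), so N-benzylation does not compete.

Step 5
Reactants: 4, 2-(dec-9-en-1-yl)-2-methyl-1,3-dioxolane; 7, 3-(benzyloxy)-6-iodo-2-methylpyridine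
Product: 8, 3-(benzyloxy)-2-methyl-6-[10-(2-methyl-1,3-dioxolan-2-yl)decyl]pyridine
Conditions: (i) 4 (1.3 equiv), 9-BBN-H, THF, 0 °C → rt; (ii) 7, PdCl2(dppf)·CH2Cl2 (5 mol%), 3 M aq K3PO4, DMF, 60 °C
Reagents that add atoms: none
Why: Anti-Markovnikov hydroboration followed by B-alkyl Suzuki–Miyaura coupling forms the C6–C1′ bond; 2-iodopyridines add oxidatively fast, dppf suppresses β-hydride elimination, and the ketal and benzyl ether tolerate the base.

Step 6
Reactants: 8, 3-(benzyloxy)-2-methyl-6-[10-(2-methyl-1,3-dioxolan-2-yl)decyl]pyridine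
Product: 9, (2R,3R,6S)-3-(benzyloxy)-2-methyl-6-[10-(2-methyl-1,3-dioxolan-2-yl)decyl]piperidine
Conditions: (i) TMSBr/MeOH (1.00 equiv each), CH2Cl2, 0 °C, evaporate (gives anhydrous 8·HBr); (ii) [{Ir(H)((S)-SegPhos)}2(μ-Cl)3]Cl (1.5 mol%), H2 (50 bar), 1,4-dioxane, 40 °C, 24 h; (iii) aq K2CO3; ee upgraded by crystallising the dibenzoyl-tartrate salt if needed
Reagents that add atoms: none
Why: Proposed new method: Ir(III)–H/chiral bisphosphine asymmetric ionic hydrogenation of a 2,6-dialkyl-3-alkoxypyridinium salt, a substrate class not yet shown. Outer-sphere hydride transfer to C4 gives a 1,4-dihydropyridine, C5 protonation gives the C6=N+ iminium, and its reduction by the chiral Ir–H is enantio-determining (sets C6). The remaining 2-methyl-3-benzyloxy enamine/iminium pair epimerises at C3 (dynamic kinetic resolution) and takes axial hydride at C2 on the conformer with pseudo-axial OBn (A(1,2) strain with 2-Me), anti to OBn and on the face of H-6, giving the all-cis 2R,3R,6S triad. The closest known reaction type is Ir–diphosphine asymmetric hydrogenation of 2,6-disubstituted pyridinium HX salts and of N-benzyl 3-hydroxypyridinium salts to cis-piperidines.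

Step 7
Reactants: 9, (2R,3R,6S)-3-(benzyloxy)-2-methyl-6-[10-(2-methyl-1,3-dioxolan-2-yl)decyl]piperidine
Product: 10, tert-butyl (2R,3R,6S)-3-(benzyloxy)-2-methyl-6-[10-(2-methyl-1,3-dioxolan-2-yl)decyl]piperidine-1-carboxylate
Conditions: Boc2O (2.5 equiv), Et3N, THF, 55 °C
Reagents that add atoms: di-tert-butyl dicarbonate, CC(C)(C)OC(=O)OC(=O)OC(C)(C)C
Why: Carbamate formation on the hindered 2,6-cis-dialkyl amine (excess reagent and heat) blocks aza-Michael addition and O→N acyl transfer in the later steps; stereocentres are untouched.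

Step 8
Reactants: 10, the N-Boc benzyl ether
Product: 11, tert-butyl (2R,3R,6S)-3-hydroxy-2-methyl-6-[10-(2-methyl-1,3-dioxolan-2-yl)decyl]piperidine-1-carboxylate
Conditions: H2 (1 atm), 20% Pd(OH)2/C, EtOH, rt
Reagents that add atoms: none
Why: Neutral hydrogenolysis of the benzyl ether; Boc and dioxolane are stable and the C–O stereocentre is retained.

Step 9
Reactants: 11, the N-Boc alcohol; 12, acryloyl chloride
Product: 13, tert-butyl (2R,3R,6S)-2-methyl-6-[10-(2-methyl-1,3-dioxolan-2-yl)decyl]-3-(prop-2-enoyloxy)piperidine-1-carboxylate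
Conditions: 12 (1.5 equiv), Et3N, DMAP (5 mol%), BHT (trace), CH2Cl2, −20 → 0 °C
Reagents that add atoms: none
Why: O-acylation of the secondary alcohol with retention at C3; in the N-Boc 2,6-diaxial conformer the 3-OH is equatorial and accessible.

Step 10
Reactants: 14, catechol
Product: 15, 2-methoxyphenol (guaiacol)
Conditions: MeI (1.0 equiv), K2CO3 (1.0 equiv), acetone, reflux; base extraction and distillation
Reagents that add atoms: iodomethane, CI
Why: Williamson mono-O-methylation; the mono-ether is separated from veratrole (non-acidic) and catechol (water-soluble).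

Step 11
Reactants: 15, 2-methoxyphenol
Product: 16, 4-bromo-2-methoxyphenol
Conditions: NBS (1.0 equiv), MeCN, −10 → 0 °C
Reagents that add atoms: N-bromosuccinimide, O=C1CCC(=O)N1Br
Why: Electrophilic aromatic bromination directed para to the free phenol, the stronger activator.

Step 12
Reactants: 16, 4-bromo-2-methoxyphenol
Product: 17, 4-bromo-2-methoxy-1-(methoxymethoxy)benzene
Conditions: MOMCl, i-Pr2NEt, CH2Cl2, 0 °C → rt
Reagents that add atoms: chloromethyl methyl ether, COCCl
Why: Phenol protection as an acid-labile MOM acetal that survives the basic Heck conditions and falls off in the final acid step.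

Step 13
Reactants: 13, the piperidinyl acrylate; 17, 4-bromo-2-methoxy-1-(methoxymethoxy)benzene
Product: 18, tert-butyl (2R,3R,6S)-3-{[(2E)-3-[3-methoxy-4-(methoxymethoxy)phenyl]prop-2-enoyl]oxy}-2-methyl-6-[10-(2-methyl-1,3-dioxolan-2-yl)decyl]piperidine-1-carboxylate
Conditions: Pd2(dba)3 (1.5 mol%), [(t-Bu)3PH]BF4 (6 mol%), Cy2NMe (1.2 equiv), 1,4-dioxane, 70 °C
Reagents that add atoms: none
Why: Mizoroki–Heck arylation of the acrylate; the bulky electron-rich phosphine activates the electron-rich aryl bromide, and syn-insertion/syn-β-H elimination gives the E-cinnamate only.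

Step 14
Reactants: 18, the fully protected feruloyl ester
Product: 19, (+)-3-O-feruloylcassine, (2R,3R,6S)-2-methyl-6-(11-oxododecyl)piperidin-3-yl (2E)-3-(4-hydroxy-3-methoxyphenyl)prop-2-enoate
Conditions: TFA/CH2Cl2/H2O (10:10:1), 0 °C → rt; then cold aq NaHCO3 to pH 8, rapid extraction (store as the TFA or HCl salt)
Reagents that add atoms: water, O
Why: One acidolysis removes Boc, the aryl MOM acetal and the dioxolane while the cinnamate ester survives; cold, brief free-basing limits O→N acyl migration, and no stereocentre is touched.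

**Compound list**
1 | 6-chlorohexan-2-one | CC(=O)CCCCCl | starting material
2 | 2-(4-chlorobutyl)-2-methyl-1,3-dioxolane | CC1(CCCCCl)OCCO1 | intermediate
3 | 6-bromohex-1-ene | C=CCCCCBr | starting material
4 | 2-(dec-9-en-1-yl)-2-methyl-1,3-dioxolane | C=CCCCCCCCCC1(C)OCCO1 | intermediate
5 | 2-methylpyridin-3-ol | Cc1ncccc1O | starting material
6 | 6-iodo-2-methylpyridin-3-ol | Cc1nc(I)ccc1O | intermediate
7 | 3-(benzyloxy)-6-iodo-2-methylpyridine | Cc1nc(I)ccc1OCc1ccccc1 | intermediate
8 | 3-(benzyloxy)-2-methyl-6-[10-(2-methyl-1,3-dioxolan-2-yl)decyl]pyridine | Cc1nc(CCCCCCCCCCC2(C)OCCO2)ccc1OCc1ccccc1 | intermediate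
9 | (2R,3R,6S)-3-(benzyloxy)-2-methyl-6-[10-(2-methyl-1,3-dioxolan-2-yl)decyl]piperidine | c1ccccc1CO[C@@H]2CC[C@H](CCCCCCCCCCC3(C)OCCO3)N[C@@H]2C | intermediate
10 | tert-butyl (2R,3R,6S)-3-(benzyloxy)-2-methyl-6-[10-(2-methyl-1,3-dioxolan-2-yl)decyl]piperidine-1-carboxylate | c1ccccc1CO[C@@H]2CC[C@H](CCCCCCCCCCC3(C)OCCO3)N(C(=O)OC(C)(C)C)[C@@H]2C | intermediate
11 | tert-butyl (2R,3R,6S)-3-hydroxy-2-methyl-6-[10-(2-methyl-1,3-dioxolan-2-yl)decyl]piperidine-1-carboxylate | O[C@@H]1CC[C@H](CCCCCCCCCCC2(C)OCCO2)N(C(=O)OC(C)(C)C)[C@@H]1C | intermediate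
12 | acryloyl chloride | C=CC(=O)Cl | starting material
13 | tert-butyl (2R,3R,6S)-2-methyl-6-[10-(2-methyl-1,3-dioxolan-2-yl)decyl]-3-(prop-2-enoyloxy)piperidine-1-carboxylate | C=CC(=O)O[C@@H]1CC[C@H](CCCCCCCCCCC2(C)OCCO2)N(C(=O)OC(C)(C)C)[C@@H]1C | intermediate
14 | catechol (benzene-1,2-diol) | Oc1ccccc1O | starting material
15 | 2-methoxyphenol | COc1ccccc1O | intermediate
16 | 4-bromo-2-methoxyphenol | COc1cc(Br)ccc1O | intermediate
17 | 4-bromo-2-methoxy-1-(methoxymethoxy)benzene | COCOc1ccc(Br)cc1OC | intermediate
18 | tert-butyl (2R,3R,6S)-3-{[(2E)-3-[3-methoxy-4-(methoxymethoxy)phenyl]prop-2-enoyl]oxy}-2-methyl-6-[10-(2-methyl-1,3-dioxolan-2-yl)decyl]piperidine-1-carboxylate | COCOc1ccc(/C=C/C(=O)O[C@@H]2CC[C@H](CCCCCCCCCCC3(C)OCCO3)N(C(=O)OC(C)(C)C)[C@@H]2C)cc1OC | intermediate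
19 | (+)-3-O-feruloylcassine | COc1cc(/C=C/C(=O)O[C@@H]2CC[C@H](CCCCCCCCCCC(C)=O)N[C@@H]2C)ccc1O | target

**Totals**
- Total step count: 14.
- Longest linear sequence: 9 steps (3 → 4 → 5 → 6 → 7 → 8 → 9 → 13 → 14; the side-chain branch 1 → 2 → 5 … is also 9; the aryl branch is 5).

**Three steps most likely to fail**
1. Step 6 (proposed new asymmetric pyridinium hydrogenation): ee, cis-selectivity or conversion may be inadequate. Fallback with known chemistry: hydrogenate 8 over Rh/Al2O3 or PtO2 to the racemic all-cis piperidinol (established for 6-alkyl-2-methylpyridin-3-ols; the benzyl group is lost at the same time), N-Boc protect, and resolve the alcohol by lipase-catalysed acylation (CAL-B, vinyl acetate) or the amine by dibenzoyl-tartrate salt crystallisation. The resolved (2R,3R,6S) alcohol rejoins the route at compound 11.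
2. Step 5 (B-alkyl Suzuki on the 2-iodopyridine): protodeboronation or slow transmetalation may occur. Fallback: change the organometallic partner by converting 4 into the primary iodide (9-BBN, then I2/NaOMe), forming the alkylzinc iodide (Zn, LiCl) and running a Negishi coupling with 7 (Pd/CPhos).
3. Step 13 (Heck on the advanced acrylate): acrylate polymerisation or sluggish oxidative addition of the electron-rich bromide may occur. Fallback: move the Heck to the simple fragment (17 + acrylic acid gives MOM-protected ferulic acid) and join it to alcohol 11 by Yamaguchi or Steglich esterification, then carry out step 14 unchanged.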